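A small charge of catalyst, 6.00 mM of Xc against 200 mM of Xa, has to carry Sunday's flask, and that flask is charged exactly as Monday's. So Monday's readings are my way of reaching 10 min.

| flask | Xa | Xb | Xc | time |
|---|---|---|---|---|
| Monday's | 200 mM | 300 mM | 6.00 mM |  |
| Thursday's | 200 mM | 300 mM | 9.00 mM |  |
| Wednesday's | 200 mM | 150 mM | 6.00 mM |  |
| Sunday's | 200 mM | 300 mM | 6.00 mM | 10 min |

| run | time / min | [Xa] / mM |
|---|---|---|
| Monday's run | 0.12 | 195.2 |
| Monday's run | 0.37 | 184.1 |
| Monday's run | 0.71 | 170.1 |
| Monday's run | 1.1 | 153.3 |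
| Monday's run | 1.6 | 133.6 |
| Monday's run | 2.1 | 114.3 |
| Monday's run | 2.7 | 93.6 |
| Monday's run | 3.4 | 75.0 |
| Thursday's run | 0.12 | 194.2 |
| Thursday's run | 0.37 | 179.7 |
| Thursday's run | 0.71 | 160.5 |
| Thursday's run | 1.1 | 140.4 |
| Thursday's run | 1.6 | 116.2 |
| Thursday's run | 2.1 | 96.0 |
| Thursday's run | 2.7 | 76.1 |
| Thursday's run | 3.4 | 58.8 |
| Wednesday's run | 0.12 | 194.6 |
| Wednesday's run | 0.37 | 190.5 |
| Wednesday's run | 0.71 | 183.7 |
| Wednesday's run | 1.1 | 170.2 |
| Wednesday's run | 1.6 | 159.7 |
| Wednesday's run | 2.1 | 147.8 |
| Wednesday's run | 2.7 | 136.7 |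
| Wednesday's run | 3.4 | 125.4 |

(scatter of a reading: 1 mM)

* how the opening rate goes with [Xc] round the charge of the Monday's run: the exponent of the rate at two percent of Xa gone to Xp
* how the opening rate goes with [Xb] round the charge of the Monday's run: the exponent of the rate at two percent of Xa gone to Xp
* Xa in the Sunday's run at 10 min, as a share of the Xa charged

- Overall: Xa + Xb -> Xp, with Xc as catalyst.
- Constant volume, constant temperature.
- What is held in complexes is read along with the free species.
- "The second partner" is Xb.
- An order is taken over about fifteen percent of the charge, up and down.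

In Sunday's flask Xa is the limiting reagent, and the charge leaves 100 mM of Xb over if Xa reaches zero. So I turn the question round: what must hold for Sunday's Xa to reach zero by 10 min? It is enough that Monday's last fall continues straight. Between 2.1 min and 3.4 min Xa drops at 30.2 mM min⁻¹, and that line hits zero at 5.88 min, well before the time asked.

But a straight fall makes the drop of ln[Xa] per minute climb without stopping, and I can test that at both ends of Monday's run. At the opening it reads 0.233 min⁻¹. Over the last two spans it reads 0.333 min⁻¹ and then 0.316 min⁻¹, a difference inside the scatter of about 0.0269 min⁻¹. Within that scatter, I read no further climb in Monday's run.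

So I carry 0.324 min⁻¹, the tail constant: the drop of ln[Xa] per minute once that drop has stopped climbing. Joined to Monday's last reading, it leaves 8.83 mM of Xa at 10 min, which is 4.42 % of the charge.

The forecast gives 0.55 for Xc, 0.75 for Xb and 4.5 % for Sunday's share, 0.080 percentage points above mine: “Carrying this on from 3.4 min with k about 0.35 per min over 6.6 min leaves about 8 mM, roughly 4–5%.”

The flask gives 0.84 for Xc, 0.48 for Xb and 4.97 % for Sunday's share.

    Xc + Xa ⇌ Xc.Xa, settled at all times (10.70 L mol⁻¹)
    Xc.Xa + Xb ⇌ Xc.Xa.Xb, settled at all times (13.60 L mol⁻¹)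
    Xc.Xa.Xb → Xp + Xc (10.38 min⁻¹)
    2 Xc ⇌ Xc2, settled at all times (2020 L mol⁻¹)
    Xa + Xb + Xp → 2 Xp (5.448 L² mol⁻² min⁻¹)

Both exponents are taken at two percent of Xa turned, where Monday's run makes Xp at 40 mM min⁻¹. From Monday's last reading to Sunday's share at 10 min, the drop of ln[Xa] averages 0.306 min⁻¹, against the tail constant of 0.324 min⁻¹. The same rule on Wednesday's last readings gives 0.126 min⁻¹, which puts that run at half its Xa turned by 5.19 min; Wednesday's run reaches it at 5.50 min.

The earlier runs and the new flask stem from a simulated flask from invented constants; noise was put on by code.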